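**Retrosynthetic overview**

1. Target ← acetonide hydrolysis ← removal of the C3 oxygen (NaBH4, then Barton–McCombie) from a 3-oxo bicyclic acetonide.
2. Key step: Mn(OAc)3/Cu(OAc)2 oxidative radical bicyclisation of an acyclic α-methyl β-keto ester that already carries the finished 12R,13R side chain. Ring A closes first (C4–C5), ring B second (C9–C10), and divalent copper terminates to the C8 exocyclic methylene. This replaces a cation–olefin cyclisation and a late diene dihydroxylation.
3. The chair–chair transition state fixes the four ring centres relative to one another. The remote side chain cannot bias the absolute sense, so the diastereomer with the target's decalin is separated from its ring-antipodal partner directly after the cyclisation.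
4. Acyclic precursor ← dianion of methyl 2-methylacetoacetate + terminal allylic bromide (SeO2 allylic oxidation, Appel).
5. Side-chain stereocentres are set first on geranylacetone: L-proline α-aminoxylation (C12), then chelation-controlled vinyl Grignard addition (C13).

Assumption: (E)-geranylacetone (≥96% E) is bought as such; labels C1–C20 in the text are labdane numbering of the target.

**Route**

Step 1
Reactants: 1 (E)-geranylacetone
Product: 3 (3R,5E)-3-hydroxy-6,10-dimethylundeca-5,9-dien-2-one, via anilinooxy ketone 2 (not isolated)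
Conditions: L-proline (20 mol%), PhNO (slow addition; 1 in threefold excess, recovered), DMSO, 25 °C; then CuSO4·5H2O (30 mol%), MeOH, 0 °C
Reagents that add atoms: nitrosobenzene, O=Nc1ccccc1
Why: Proline enamine catalysis (organocatalytic α-aminoxylation) engages the more substituted E-enamine of the methyl ketone and delivers the nitroso oxygen to one face, as for cyclohexanone and aldehydes where L-proline gives the R α-oxy carbonyl, so C12 is set as R; copper-mediated N–O cleavage then frees the hydroxyl without touching the isolated alkenes.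

Step 2
Reactants: 3 (3R,5E)-3-hydroxy-6,10-dimethylundeca-5,9-dien-2-one
Product: 4 (3R,4R,6E)-3,7,11-trimethyldodeca-1,6,10-triene-3,4-diol
Conditions: CH2=CHMgBr (3 equiv), THF, −78 → −30 °C; aq. NH4Cl
Reagents that add atoms: vinylmagnesium bromide, C=C[Mg]Br
Why: Cram-chelate-controlled Grignard addition: the first equivalent forms a five-membered magnesium alkoxide–ketone chelate and the vinyl group adds to the carbonyl face on the hydrogen side of C12, away from the C11 methylene, which sets C13 as R.

Step 3
Reactants: 4 (3R,4R,6E)-3,7,11-trimethyldodeca-1,6,10-triene-3,4-diol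
Product: 5 (4R,5R)-4-[(2E)-3,7-dimethylocta-2,6-dien-1-yl]-5-ethenyl-2,2,5-trimethyl-1,3-dioxolane
Conditions: Me2C(OMe)2, pyridinium p-toluenesulfonate (5 mol%), CH2Cl2, 25 °C
Reagents that add atoms: 2,2-dimethoxypropane, COC(C)(C)OC
Why: Acid-catalysed transketalisation ties the diol into an isopropylidene acetal that masks both hydroxyls for the oxidation, strong-base and radical steps, with no stereocentre touched.

Step 4
Reactants: 5 (4R,5R)-4-[(2E)-3,7-dimethylocta-2,6-dien-1-yl]-5-ethenyl-2,2,5-trimethyl-1,3-dioxolane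
Product: 6 (2E,6E)-8-[(4R,5R)-5-ethenyl-2,2,5-trimethyl-1,3-dioxolan-4-yl]-2,6-dimethylocta-2,6-dien-1-ol
Conditions: SeO2 (0.3 equiv), t-BuOOH (3 equiv), salicylic acid (0.1 equiv), CH2Cl2, 0 → 25 °C
Reagents that add atoms: tert-butyl hydroperoxide, CC(C)(C)OO
Why: SeO2-catalysed allylic oxidation (ene reaction then 2,3-sigmatropic shift) is selective for the E methyl of the terminal, most accessible trisubstituted alkene and gives the E allylic alcohol, while the vinyl group has no allylic hydrogen.

Step 5
Reactants: 6 (2E,6E)-8-[(4R,5R)-5-ethenyl-2,2,5-trimethyl-1,3-dioxolan-4-yl]-2,6-dimethylocta-2,6-dien-1-ol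
Product: 7 (4R,5R)-4-[(2E,6E)-8-bromo-3,7-dimethylocta-2,6-dien-1-yl]-5-ethenyl-2,2,5-trimethyl-1,3-dioxolane
Conditions: CBr4, PPh3, 2,6-lutidine, CH2Cl2, −20 → 0 °C
Reagents that add atoms: carbon tetrabromide, BrC(Br)(Br)Br
Why: Appel bromination displaces the oxyphosphonium ion of the primary allylic alcohol by SN2 under near-neutral conditions, so alkene geometry and the acetal survive.

Step 6
Reactants: 7 (4R,5R)-4-[(2E,6E)-8-bromo-3,7-dimethylocta-2,6-dien-1-yl]-5-ethenyl-2,2,5-trimethyl-1,3-dioxolane; 8 methyl 2-methyl-3-oxobutanoate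
Product: 10 methyl (6E,10E)-12-[(4R,5R)-5-ethenyl-2,2,5-trimethyl-1,3-dioxolan-4-yl]-2,6,10-trimethyl-3-oxododeca-6,10-dienoate, via acetoacetate dianion 9 (not isolated)
Conditions: 8, NaH, THF, 0 °C; n-BuLi, 0 °C; then 7, 0 °C
Reagents that add atoms: none
Why: Weiler dianion alkylation: the more basic terminal carbanion displaces the allylic bromide (SN2) and attaches the polyene chain at the γ-carbon, leaving the α-methyl β-keto ester needed for enolate oxidation; the epimeric α-centre is erased in the next step.

Step 7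
Reactants: 10 methyl (6E,10E)-12-[(4R,5R)-5-ethenyl-2,2,5-trimethyl-1,3-dioxolan-4-yl]-2,6,10-trimethyl-3-oxododeca-6,10-dienoate
Product: 11 methyl (1R,4aR,5S,8aR)-5-{[(4R,5R)-5-ethenyl-2,2,5-trimethyl-1,3-dioxolan-4-yl]methyl}-1,4a-dimethyl-6-methylidene-2-oxodecahydronaphthalene-1-carboxylate
Conditions: Mn(OAc)3·2H2O (2.2 equiv), Cu(OAc)2·H2O (1 equiv), NaOAc (2 equiv), degassed AcOH, 25 °C; then preparative HPLC on silica
Reagents that add atoms: none
Why: Oxidative free-radical polyene cyclisation: the trivalent manganese enolate gives the C4 radical, which closes ring A and then ring B by two 6-endo additions through a chair–chair array in which the E alkenes impose the trans ring fusion and the equatorial C9 chain while the ester, anti to the ketone oxygen in the radical, ends up axial and cis to the C10 methyl, and divalent copper oxidises the final tertiary C8 radical by elimination toward the methyl group to give the exocyclic alkene; because the side-chain centres are too far from the first ring closure to bias it, the diastereomer with the mirror-image decalin forms in about the same amount and is removed by the chromatography, so at most half of the cyclised material is 11.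

Step 8
Reactants: 11 methyl (1R,4aR,5S,8aR)-5-{[(4R,5R)-5-ethenyl-2,2,5-trimethyl-1,3-dioxolan-4-yl]methyl}-1,4a-dimethyl-6-methylidene-2-oxodecahydronaphthalene-1-carboxylate
Product: 12 methyl (1R,2S,4aR,5S,8aR)-5-{[(4R,5R)-5-ethenyl-2,2,5-trimethyl-1,3-dioxolan-4-yl]methyl}-2-hydroxy-1,4a-dimethyl-6-methylidenedecahydronaphthalene-1-carboxylate
Conditions: NaBH4 (1.5 equiv), MeOH, −20 → 0 °C
Reagents that add atoms: none
Why: Hydride reduction of the ketone (NaBH4): hydride enters axially on the α-face, away from the axial C4 ester and C10 methyl on the β-face, and gives the equatorial 3β (2S) alcohol while the hindered neopentyl ester is not reduced; this centre is removed again in step 10, so its configuration is not critical.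

Step 9
Reactants: 12 methyl (1R,2S,4aR,5S,8aR)-5-{[(4R,5R)-5-ethenyl-2,2,5-trimethyl-1,3-dioxolan-4-yl]methyl}-2-hydroxy-1,4a-dimethyl-6-methylidenedecahydronaphthalene-1-carboxylate
Product: 13 methyl (1R,2S,4aR,5S,8aR)-5-{[(4R,5R)-5-ethenyl-2,2,5-trimethyl-1,3-dioxolan-4-yl]methyl}-2-[(1H-imidazol-1-ylcarbonothioyl)oxy]-1,4a-dimethyl-6-methylidenedecahydronaphthalene-1-carboxylate
Conditions: 1,1'-thiocarbonyldiimidazole (2 equiv), 4-(dimethylamino)pyridine (0.2 equiv), toluene, 90 °C
Reagents that add atoms: 1,1'-thiocarbonyldiimidazole, S=C(n1ccnc1)n1ccnc1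
Why: Neutral thioacylation of the hindered secondary alcohol (activation for Barton–McCombie deoxygenation) avoids the free alkoxide that could open the β-hydroxy ester by retro-aldol cleavage.

Step 10
Reactants: 13 methyl (1R,2S,4aR,5S,8aR)-5-{[(4R,5R)-5-ethenyl-2,2,5-trimethyl-1,3-dioxolan-4-yl]methyl}-2-[(1H-imidazol-1-ylcarbonothioyl)oxy]-1,4a-dimethyl-6-methylidenedecahydronaphthalene-1-carboxylate
Product: 14 methyl (1S,4aR,5S,8aR)-5-{[(4R,5R)-5-ethenyl-2,2,5-trimethyl-1,3-dioxolan-4-yl]methyl}-1,4a-dimethyl-6-methylidenedecahydronaphthalene-1-carboxylate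
Conditions: Bu3SnH (2 equiv), 2,2'-azobis(2-methylpropionitrile) (0.2 equiv), toluene, 110 °C
Reagents that add atoms: none
Why: Barton–McCombie radical deoxygenation: the stannyl radical adds to the thiocarbonyl, the C3–O bond fragments and the secondary C3 radical takes hydrogen from Bu3SnH, with neither alkene placed to trap it and no stereocentre affected (the C1 descriptor changes from R to S only because the priorities change).

Step 11
Reactants: 14 methyl (1S,4aR,5S,8aR)-5-{[(4R,5R)-5-ethenyl-2,2,5-trimethyl-1,3-dioxolan-4-yl]methyl}-1,4a-dimethyl-6-methylidenedecahydronaphthalene-1-carboxylate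
Product: 15 methyl (1S,4aR,5S,8aR)-5-[(2R,3R)-2,3-dihydroxy-3-methylpent-4-en-1-yl]-1,4a-dimethyl-6-methylidenedecahydronaphthalene-1-carboxylate
Conditions: AcOH/H2O/THF (3:1:1), 40 °C
Reagents that add atoms: none
Why: Acid-catalysed acetal hydrolysis cleaves at the acetal carbon, so both C–O bonds at C12 and C13 and their configurations are retained, and these mild conditions spare the exocyclic alkene, the tertiary allylic alcohol and the hindered methyl ester.

**Compound list**

1 | (E)-geranylacetone, (5E)-6,10-dimethylundeca-5,9-dien-2-one | CC(=O)CC/C=C(\C)CCC=C(C)C | starting material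
2 | (3R,5E)-3-(anilinooxy)-6,10-dimethylundeca-5,9-dien-2-one (not isolated) | CC(=O)[C@H](ONc1ccccc1)C/C=C(\C)CCC=C(C)C | intermediate
3 | (3R,5E)-3-hydroxy-6,10-dimethylundeca-5,9-dien-2-one | CC(=O)[C@H](O)C/C=C(\C)CCC=C(C)C | intermediate
4 | (3R,4R,6E)-3,7,11-trimethyldodeca-1,6,10-triene-3,4-diol | C=C[C@@](C)(O)[C@H](O)C/C=C(\C)CCC=C(C)C | intermediate
5 | (4R,5R)-4-[(2E)-3,7-dimethylocta-2,6-dien-1-yl]-5-ethenyl-2,2,5-trimethyl-1,3-dioxolane | C=C[C@@]1(C)OC(C)(C)O[C@@H]1C/C=C(\C)CCC=C(C)C | intermediate
6 | (2E,6E)-8-[(4R,5R)-5-ethenyl-2,2,5-trimethyl-1,3-dioxolan-4-yl]-2,6-dimethylocta-2,6-dien-1-ol | C=C[C@@]1(C)OC(C)(C)O[C@@H]1C/C=C(\C)CC/C=C(\C)CO | intermediate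
7 | (4R,5R)-4-[(2E,6E)-8-bromo-3,7-dimethylocta-2,6-dien-1-yl]-5-ethenyl-2,2,5-trimethyl-1,3-dioxolane | C=C[C@@]1(C)OC(C)(C)O[C@@H]1C/C=C(\C)CC/C=C(\C)CBr | intermediate
8 | methyl 2-methyl-3-oxobutanoate (methyl 2-methylacetoacetate) | COC(=O)C(C)C(C)=O | starting material
9 | sodium lithium dianion of methyl 2-methyl-3-oxobutanoate (not isolated) | [Na+].[Li+].[CH2-]C(=O)[C-](C)C(=O)OC | intermediate
10 | methyl (6E,10E)-12-[(4R,5R)-5-ethenyl-2,2,5-trimethyl-1,3-dioxolan-4-yl]-2,6,10-trimethyl-3-oxododeca-6,10-dienoate (both C2 epimers) | C=C[C@@]1(C)OC(C)(C)O[C@@H]1C/C=C(\C)CC/C=C(\C)CCC(=O)C(C)C(=O)OC | intermediate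
11 | methyl (1R,4aR,5S,8aR)-5-{[(4R,5R)-5-ethenyl-2,2,5-trimethyl-1,3-dioxolan-4-yl]methyl}-1,4a-dimethyl-6-methylidene-2-oxodecahydronaphthalene-1-carboxylate (3-oxo labdane acetonide, ring series of the target) | C=C[C@@]1(C)OC(C)(C)O[C@@H]1C[C@H]2C(=C)CC[C@@H]3[C@]2(C)CCC(=O)[C@]3(C)C(=O)OC | intermediate
12 | methyl (1R,2S,4aR,5S,8aR)-5-{[(4R,5R)-5-ethenyl-2,2,5-trimethyl-1,3-dioxolan-4-yl]methyl}-2-hydroxy-1,4a-dimethyl-6-methylidenedecahydronaphthalene-1-carboxylate (3β-alcohol) | C=C[C@@]1(C)OC(C)(C)O[C@@H]1C[C@H]2C(=C)CC[C@@H]3[C@]2(C)CC[C@H](O)[C@]3(C)C(=O)OC | intermediate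
13 | methyl (1R,2S,4aR,5S,8aR)-5-{[(4R,5R)-5-ethenyl-2,2,5-trimethyl-1,3-dioxolan-4-yl]methyl}-2-[(1H-imidazol-1-ylcarbonothioyl)oxy]-1,4a-dimethyl-6-methylidenedecahydronaphthalene-1-carboxylate | C=C[C@@]1(C)OC(C)(C)O[C@@H]1C[C@H]2C(=C)CC[C@@H]3[C@]2(C)CC[C@H](OC(=S)n4ccnc4)[C@]3(C)C(=O)OC | intermediate
14 | methyl (1S,4aR,5S,8aR)-5-{[(4R,5R)-5-ethenyl-2,2,5-trimethyl-1,3-dioxolan-4-yl]methyl}-1,4a-dimethyl-6-methylidenedecahydronaphthalene-1-carboxylate | C=C[C@@]1(C)OC(C)(C)O[C@@H]1C[C@H]2C(=C)CC[C@@H]3[C@]2(C)CCC[C@]3(C)C(=O)OC | intermediate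
15 | methyl (1S,4aR,5S,8aR)-5-[(2R,3R)-2,3-dihydroxy-3-methylpent-4-en-1-yl]-1,4a-dimethyl-6-methylidenedecahydronaphthalene-1-carboxylate, i.e. methyl (12R,13R)-12,13-dihydroxylabda-8(17),14-dien-19-oate (CNP0138527.1) | C=C[C@@](C)(O)[C@H](O)C[C@H]1C(=C)CC[C@@H]2[C@]1(C)CCC[C@]2(C)C(=O)OC | target

**Step count and risks**

Total step count: 11. Longest linear sequence: 11 steps (1 → 15); 8 enters at step 6.

Three steps most likely to fail:

Step 7 (radical bicyclisation). The risks are:
- oxidation of the intermediate C10 radical before ring B closes;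
- endocyclic alkene isomers from the termination;
- partial acetal loss in AcOH;
- the separation from the ring-antipodal diastereomer, which caps the yield of 11 at half of the cyclised material. The two differ at centres only two bonds apart (C9 and C12), so they are expected to resolve on silica, but this is untested.

The fallback sets out from 10 and comes back at 11. It replaces oxidative termination by group transfer and a separate elimination. The sodium enolate of 10 (NaH, THF, 0 °C) is selenenylated with PhSeCl at −78 °C to give the α-phenylselanyl β-keto ester F1. Irradiation (sunlamp, benzene, 25 °C) starts a phenylselanyl group-transfer radical bicyclisation that ends by selenium transfer and gives the tertiary C8 selenide F2. No chelating Lewis acid is added, so the radical keeps the ester anti to the ketone oxygen and C4 is set as in step 7. Oxidation with H2O2/pyridine (CH2Cl2, 0 → 25 °C) and selenoxide syn-elimination, which favours the freely rotating methyl hydrogens, gives mainly the exocyclic alkene. 11 is then separated from its ring-antipodal diastereomer as in step 7.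

Step 10 (Barton–McCombie at C3). At 110 °C the stannyl radical can add to the vinyl group, and a hindered thiocarbonyl imidazolide can return the alcohol instead of fragmenting. The fallback sets out from 11 and comes back at 14, bypassing 12 and 13 and using no tin hydride. Ketone 11 is condensed with TsNHNH2 (EtOH, 70 °C) to the tosylhydrazone F3. Catecholborane (CHCl3, 0 °C) followed by NaOAc·3H2O at reflux reduces F3 directly to the methylene compound 14 by hydride addition to C=N, loss of sulfinate and loss of nitrogen from the diazene.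

Step 1 (aminoxylation of an acyclic methyl ketone). The risks are attack at the methyl side, N- versus O-selectivity and a modest yield based on nitrosobenzene. The fallback sets out from 1 and comes back at 3. Treatment of 1 with Me3SiCl, NaI and Et3N in MeCN gives the thermodynamic Z trimethylsilyl enol ether F4. MeLi (THF, 0 °C) releases the regiodefined lithium enolate, which is hydroxylated at −78 °C with (camphorylsulfonyl)oxaziridine to give 3. The reagent antipode that furnishes the 3R ketol is chosen by analogy with Z enolates of aryl ethyl ketones and would need confirming; the oxaziridine does not touch the isolated alkenes.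

Further compounds

F1 | step 7 | methyl (6E,10E)-12-[(4R,5R)-5-ethenyl-2,2,5-trimethyl-1,3-dioxolan-4-yl]-2,6,10-trimethyl-3-oxo-2-(phenylselanyl)dodeca-6,10-dienoate (both C2 epimers) | C=C[C@@]1(C)OC(C)(C)O[C@@H]1C/C=C(\C)CC/C=C(\C)CCC(=O)C(C)([Se]c2ccccc2)C(=O)OC
F2 | step 7 | methyl (1R,4aS,5R,8aR)-5-{[(4R,5R)-5-ethenyl-2,2,5-trimethyl-1,3-dioxolan-4-yl]methyl}-1,4a,6-trimethyl-2-oxo-6-(phenylselanyl)decahydronaphthalene-1-carboxylate (C6 epimers; ring configuration as in 11, the descriptors at C4a and C5 differ only because selenium changes the priorities) | C=C[C@@]1(C)OC(C)(C)O[C@@H]1C[C@H]2C(C)([Se]c4ccccc4)CC[C@@H]3[C@]2(C)CCC(=O)[C@]3(C)C(=O)OC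
F3 | step 10 | methyl (1R,4aR,5S,8aR)-5-{[(4R,5R)-5-ethenyl-2,2,5-trimethyl-1,3-dioxolan-4-yl]methyl}-1,4a-dimethyl-6-methylidene-2-[2-(4-methylbenzenesulfonyl)hydrazinylidene]decahydronaphthalene-1-carboxylate | C=C[C@@]1(C)OC(C)(C)O[C@@H]1C[C@H]2C(=C)CC[C@@H]3[C@]2(C)CCC(=NNS(=O)(=O)c4ccc(C)cc4)[C@]3(C)C(=O)OC
F4 | step 1 | trimethyl{[(2Z,5E)-6,10-dimethylundeca-2,5,9-trien-2-yl]oxy}silane | C/C(O[Si](C)(C)C)=C/C/C=C(\C)CCC=C(C)C
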